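## The problem

The target 29 has a 3-substituted furan linked by two CH2 groups to the C9 ketone, and a core in which a γ-lactone (C19, O, C6) is cis-fused to a cyclohexane (ring A: C1 to C5 and C10) across the C4–C5 bond. Labdane numbers are used throughout: C4 carries CH3 and the lactone carbonyl C19, C5 is the ring-fusion CH, C10 carries CH3 and the furyl ketone C9, C6 is the lactone O–CH, C7 the CH–OAc and C8 the acetyl carbonyl. There are five stereocentres (4S, 5R, 10S, 6S, 7S). C5 lies between the two quaternary carbons C4 and C10, with C6 cis to C19 and trans to C9. C6 and C7 form an anti-1,2-dioxygenated pair outside the ring. C4 is a doubly carbonyl-substituted quaternary carbon and can be made alone as one enantiomer, so it has to steer C5 and C10 during ring closure. C6 and C7 sit on a crowded exocyclic carbon and need reagent control. The furan excludes ozone, peracids, halogens and strong aqueous acid; the β-acyloxy α-acetoxy ketone (C6 to C8) eliminates and epimerises under base and must be finished last; the C9 ketone must stay masked while carbanions are used. The enabling feature is the C5–C10 bond, which joins the ring-fusion CH to a quaternary carbon bearing a methyl group. Hydrogen-atom transfer to a C10=CH2 alkene creates that methyl and a tertiary C10 radical together. The radical can add to C5 of a C5=C6 acceptor whose activating group at C6 later becomes the C6 oxygen.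

## Retrosynthesis

**End game (29 from 28, 27, 26).** The C9 ketone is released last from dioxolane 28, so no enolisable ketone is present during carbanion chemistry. The O7 acetate is cut next (28 to 27), which limits the time the elimination-prone C6–C8 array is exposed. The lactone C19–O6 bond is then opened to hydroxy ester 26. Lactonising before acetylating ties up O6, so O7 is the only free hydroxyl and needs no differentiation. The forward closure needs only the cis relation of C6 and C19, which the ring already provides.

**C6–C7 (26 from 24 and 25).** The bond between the two carbinol carbons is cut as an aldol between aldehyde 24 and hydroxyacetone 25. This one cut removes four carbons and both side-chain stereocentres, and an amine-catalysed enamine aldol gives the anti-diol directly. The neighbouring option, olefination to an E-enone followed by syn-dihydroxylation, would give the syn-diol and is longer. The forward step must override the C5 centre and must engage an aldehyde flanked by two quaternary carbons.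

**C6 oxidation level (24 from 22).** The aldehyde carbon is traced to the CH2SO2Ph group of sulfone 22. The sulfone is the group that makes C5=C6 a radical acceptor, and oxidative desulfonylation converts it into the carbonyl without a separate one-carbon operation.

**C5–C10 (22 from 21), the key cut.** Cutting C5–C10 opens ring A and removes C5 and C10 as stereocentres. It leaves the acyclic vinyl sulfone 21, whose only stereocentre is C4. Cutting C4–C5 instead (ester enolate onto an acceptor) would leave C10 as a lone all-carbon quaternary centre with no carbonyl handle, which is far harder to make as one enantiomer. The forward reaction needs 6-exo closure to outrun reduction of the radical, and needs C4 to fix both new centres.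

**C5=C6 and the C4 centre (21 from 18 and 19; 18 from 17, 16, 15, 14).** The vinyl sulfone comes from Horner–Wadsworth–Emmons reaction of phosphonate 19 with the non-enolisable aldehyde 18. The two carbonyl substituents of C4 (C19 and C5) are the two ester groups of the prochiral malonate 14, so C4 is created by desymmetrisation and not by C–C bond formation. Enzymatic hydrolysis gives half-ester 15; reduction of the remaining ester gives 16; methylation gives 17; oxidation gives 18. The two carbonyl groups are differentiated only after the enzyme step, so the sense of the hydrolysis can be corrected by choosing which carbonyl group is reduced.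

**C3–C4 (14 from 11 and 12).** Alkylation of dimethyl methylmalonate 12 with the primary chloride 11 attaches the whole C1–C3/C9–C12 chain in one step.

**C9 mask and C9–C10 (11 from 10; 10 from 7 and 4).** The dioxolane is needed so that the C10 radical is nucleophilic and not an α-keto radical. It comes from enone 10 by aprotic ketalisation. Enone 10 is cut at C9–C10 into the vinyl bromide 7 (as vinyllithium 8) and Weinreb amide 4. This fixes the position of the methylene group, which α-methylenation of a saturated ketone could not do (C10 and C11 are both CH2).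

**Fragments (4 from 3, from 1 and 2; 7 from 5).** Amide 4 comes from furan-3-carbaldehyde 1 and phosphonate 2 by olefination and hydrogenation. Bromide 7 comes from 5-chloropent-1-yne 5 by Markovnikov hydrobromination through alkenylborane 6.

## Roads not taken

**Alternative 1:** Both C5–C10 and C3–C4 are cut, giving 3-methyl-2-pyrone A1 as diene and the menthyloxy butenolide A2 as dienophile. A high-pressure Diels–Alder reaction would give the bridged bis-lactone A3.
- Merits: it is more convergent than the chosen plan and sets C4, C5 and C10 in one step. The acetal auxiliary at C6 is a well-established face control for butenolides. C19 is already a lactone and C6 arrives at the aldehyde oxidation level. In these respects it is better than the chosen plan.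
- Weak points: the dienophile carbon that becomes C4 is fully substituted and the diene is electron-poor, so very high pressure is needed. The regiochemistry (methyl-bearing pyrone carbon to C5) is not secured by a strong electronic bias. A3 can undergo decarboxylative cycloreversion on warming.
- After the key step: A3 has a C1=C2 alkene and a bridging oxygen on C3, both of which must be removed. The bridging carboxyl (C9) must be turned into the furylethyl ketone at a neopentyl position, and the menthyl acetal must be exchanged for the C7–C8 unit.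
- Comparison: the chosen plan sets one centre fewer in its key step and relies on unproven diastereoselection. Against that, it delivers ring A with no surplus oxygen or unsaturation and carries the furan and C9 at the right oxidation level from the start.

**Alternative 2:** C4–C5 and C6–C7 are cut inside a sacrificial second ring. Thermal intramolecular Diels–Alder reaction of triene A4 (dienyl acetate C7=C8–C19=C4 tethered to an E-enone C5=C6) would give the cis-fused octalin A5.
- Merits: the step needs no reagent and creates C4, C5, C6 and C7 from the single centre C10. The C6/C7 relationship is fixed by a concerted, ring-constrained transition state, and the O7 acetate is already present. For C6 and C7 this is more secure than the intermolecular aldol of the chosen plan.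
- Weak points: the diene terminus that becomes C4 is trisubstituted and must carry the tether on its inner position. Such dienes react slowly and tend to isomerise by 1,5-hydrogen shift.
- After the key step: the acetyl group on C6 must be exchanged for oxygen by Baeyer–Villiger oxidation and the C8=C19 alkene cleaved by ozonolysis. Both are incompatible with a furan, so C9 is carried as a silyl ether and the furyl ketone must be built late at a neopentyl carbon, next to the base-sensitive α-acetoxy ketone.
- Comparison: the chosen plan has to win C6 and C7 by catalyst control on a hindered aldehyde. Against that, it avoids all oxidative cleavage and needs only five steps after ring closure.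

**Alternative 3:** C4–C5 is cut in a ring contraction. The silyl ketene acetal of the ten-membered lactone A6 would undergo Ireland–Claisen rearrangement to the cis-2-alkenylcyclohexanecarboxylic acid A7.
- Merits: chirality transfer through a sigmatropic transition state is more predictable than the radical closure of the chosen plan. C19 emerges as a free acid cis to the C6 chain, and the C8 oxygen is already in place.
- Weak points: A7 has no methyl on C4, so the quaternary centre must be made afterwards by enolate methylation. A6 needs C10 as an isolated all-carbon quaternary stereocentre, plus C7 and C8 and a defined ring alkene, before a medium-ring lactonisation.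
- After the key step: the C6=C7 alkene gives the required anti O6/O7 pattern only by epoxidation and inverting lactonisation. C8 must be oxidised and C9 elaborated to the furyl ketone late.
- Comparison: the chosen plan has a less predictable stereochemical step. Against that, C4 is in place before ring closure and acts as the controller, and the precursor 21 is reached by routine chemistry from a malonate.

Key step: step 12

Assumption on the chemistry: pig liver esterase is taken to hydrolyse the enantiotopic ester group of 14 that leaves the (R)-half-ester 15. This is the sense known for 2-methylmalonates with long unbranched 2-alkyl chains; the functionalised chain of 14 is assumed to behave alike.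

## Route

Step 1
Reactants: 1 furan-3-carbaldehyde; 2 diethyl {2-[methoxy(methyl)amino]-2-oxoethyl}phosphonate
Product: 3 (2E)-3-(furan-3-yl)-N-methoxy-N-methylprop-2-enamide
Conditions: LiCl, DBU, MeCN, 0 °C to rt
Reagents that add atoms: none
Why: Horner–Wadsworth–Emmons olefination under Masamune–Roush conditions; the amide-stabilised phosphonate gives the (E)-alkene and the mild base does not touch the furan.

Step 2
Reactants: 3 (2E)-3-(furan-3-yl)-N-methoxy-N-methylprop-2-enamide
Product: 4 3-(furan-3-yl)-N-methoxy-N-methylpropanamide
Conditions: H2 (1 atm), Pd/C (5%), EtOAc, rt, stopped after one equivalent of H2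
Reagents that add atoms: none
Why: Catalytic hydrogenation of a conjugated 1,2-disubstituted alkene is much faster than saturation of the aromatic furan or cleavage of the N–O bond, so the side-chain alkene should be reduced selectively.

Step 3
Reactants: 5 5-chloropent-1-yne
Product: 7 2-bromo-5-chloropent-1-ene, via alkenylborane 6 (not isolated)
Conditions: 9-bromo-9-borabicyclo[3.3.1]nonane, CH2Cl2, 0 °C; then AcOH, 0 °C to rt
Reagents that add atoms: 9-bromo-9-borabicyclo[3.3.1]nonane, BrB1C2CCCC1CCC2
Why: Haloboration adds B–Br cis across the terminal alkyne with bromine on the internal carbon to give 6; protonolysis of the alkenyl C–B bond then leaves the 2-bromo-1-alkene, and the primary chloride is inert.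

Step 4
Reactants: 7 2-bromo-5-chloropent-1-ene; 4 3-(furan-3-yl)-N-methoxy-N-methylpropanamide
Product: 10 7-chloro-1-(furan-3-yl)-4-methylideneheptan-3-one, via vinyllithium 8 (not isolated), via tetrahedral lithium adduct 9 (not isolated)
Conditions: t-BuLi (2 equiv), Et2O, −78 °C; then 4, −78 °C; cold 1 M aq. HCl quench
Reagents that add atoms: none
Why: Lithium–bromine exchange gives 8, which acylates the Weinreb amide; the chelated adduct 9 survives until the quench, so there is no over-addition. The cold acidic quench protonates the liberated N,O-dimethylhydroxylamine so that it cannot add to the α-methylene ketone.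

Step 5
Reactants: 10 7-chloro-1-(furan-3-yl)-4-methylideneheptan-3-one
Product: 11 2-(5-chloropent-1-en-2-yl)-2-[2-(furan-3-yl)ethyl]-1,3-dioxolane
Conditions: Me3SiOCH2CH2OSiMe3, TMSOTf (cat.), CH2Cl2, −78 to −20 °C; pyridine quench
Reagents that add atoms: 1,2-bis(trimethylsilyloxy)ethane, C[Si](C)(C)OCCO[Si](C)(C)C
Why: Aprotic ketalisation with the bis-silyl ether of ethylene glycol under silyl triflate catalysis converts conjugated ketones into dioxolanes at low temperature. No free alcohol is present, which suppresses conjugate addition to the α-methylene ketone and spares the furan.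

Step 6
Reactants: 11 2-(5-chloropent-1-en-2-yl)-2-[2-(furan-3-yl)ethyl]-1,3-dioxolane; 12 dimethyl 2-methylpropanedioate (dimethyl methylmalonate)
Product: 14 dimethyl 2-(4-{2-[2-(furan-3-yl)ethyl]-1,3-dioxolan-2-yl}pent-4-en-1-yl)-2-methylpropanedioate, via alkyl iodide 13 (not isolated)
Conditions: Cs2CO3, NaI (cat.), DMF, 60 °C
Reagents that add atoms: none
Why: Malonate alkylation assisted by Finkelstein exchange; the iodide 13 formed in situ is reactive enough for the tertiary malonate carbanion, and ketal, alkene and furan are stable to carbonate base. The product is achiral (C4 prochiral).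

Step 7
Reactants: 14 dimethyl 2-(4-{2-[2-(furan-3-yl)ethyl]-1,3-dioxolan-2-yl}pent-4-en-1-yl)-2-methylpropanedioate
Product: 15 (2R)-6-{2-[2-(furan-3-yl)ethyl]-1,3-dioxolan-2-yl}-2-(methoxycarbonyl)-2-methylhept-6-enoic acid
Conditions: pig liver esterase, 0.1 M phosphate buffer (pH 7.5)/DMSO 9:1, rt
Reagents that add atoms: water, O
Why: Enzymatic desymmetrisation of a prochiral 2,2-disubstituted dimethyl malonate; the esterase hydrolyses one enantiotopic ester group and stops at the half-ester, which sets C4. The neutral buffer leaves ketal, alkene and furan untouched.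

Step 8
Reactants: 15 (2R)-6-{2-[2-(furan-3-yl)ethyl]-1,3-dioxolan-2-yl}-2-(methoxycarbonyl)-2-methylhept-6-enoic acid
Product: 16 (2S)-6-{2-[2-(furan-3-yl)ethyl]-1,3-dioxolan-2-yl}-2-(hydroxymethyl)-2-methylhept-6-enoic acid
Conditions: LiBH4 (3 equiv), THF, 0 to 45 °C; then aq. citric acid to pH 4
Reagents that add atoms: none
Why: Chemoselective borohydride reduction; the acid is deprotonated at once and its lithium carboxylate is inert to LiBH4, while the methyl ester is reduced. The enzyme-freed carboxyl thus becomes the future C19 and the former ester becomes C5, which is the assignment the (S)-series requires.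

Step 9
Reactants: 16 (2S)-6-{2-[2-(furan-3-yl)ethyl]-1,3-dioxolan-2-yl}-2-(hydroxymethyl)-2-methylhept-6-enoic acid
Product: 17 methyl (2S)-6-{2-[2-(furan-3-yl)ethyl]-1,3-dioxolan-2-yl}-2-(hydroxymethyl)-2-methylhept-6-enoate
Conditions: MeI, KHCO3, DMF, rt
Reagents that add atoms: iodomethane, CI
Why: O-alkylation of the carboxylate under weak base; the neopentyl primary alcohol is not alkylated and the quaternary centre cannot epimerise.

Step 10
Reactants: 17 methyl (2S)-6-{2-[2-(furan-3-yl)ethyl]-1,3-dioxolan-2-yl}-2-(hydroxymethyl)-2-methylhept-6-enoate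
Product: 18 methyl (2S)-2-formyl-6-{2-[2-(furan-3-yl)ethyl]-1,3-dioxolan-2-yl}-2-methylhept-6-enoate
Conditions: Dess–Martin periodinane, NaHCO3, CH2Cl2, 0 °C to rt
Reagents that add atoms: none
Why: Dess–Martin oxidation of a primary alcohol under buffered conditions that spare ketal and furan; the aldehyde has no α-hydrogen, so C4 is configurationally safe.

Step 11
Reactants: 18 methyl (2S)-2-formyl-6-{2-[2-(furan-3-yl)ethyl]-1,3-dioxolan-2-yl}-2-methylhept-6-enoate; 19 diethyl [(phenylsulfonyl)methyl]phosphonate
Product: 21 methyl (2S)-6-{2-[2-(furan-3-yl)ethyl]-1,3-dioxolan-2-yl}-2-methyl-2-[(E)-2-(phenylsulfonyl)ethenyl]hept-6-enoate, via sodium phosphonate carbanion 20 (not isolated)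
Conditions: NaH, THF, 0 °C; then 18, 0 °C to rt
Reagents that add atoms: none
Why: Horner–Wadsworth–Emmons olefination with the sulfonyl-stabilised carbanion 20 gives the (E)-vinyl sulfone; a preformed, alkoxide-free carbanion avoids deformylation of the α-formyl ester.

Step 12
Reactants: 21 methyl (2S)-6-{2-[2-(furan-3-yl)ethyl]-1,3-dioxolan-2-yl}-2-methyl-2-[(E)-2-(phenylsulfonyl)ethenyl]hept-6-enoate
Product: 22 methyl (1S,2R,3S)-3-{2-[2-(furan-3-yl)ethyl]-1,3-dioxolan-2-yl}-1,3-dimethyl-2-[(phenylsulfonyl)methyl]cyclohexane-1-carboxylate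
Conditions: Fe(acac)3 (0.5 equiv), PhSiH3 (3 equiv, slow addition), EtOH/ethylene glycol 5:1, 0.01 M, 60 °C
Reagents that add atoms: none
Why: An iron hydride formed from Fe(acac)3 and PhSiH3 transfers a hydrogen atom to the terminal CH2 of the 1,1-disubstituted alkene, creating the C10 methyl and a nucleophilic tertiary C10 radical. The radical adds to C5, the β-carbon of the vinyl sulfone, and the α-sulfonyl radical is reduced by divalent iron and protonated by ethanol; the closest known reaction type is the iron-hydride reductive coupling of alkenes with vinyl sulfone acceptors, including its cyclising variants. Ring A closes 6-exo-trig, helped by the polarity match and by the quaternary C4 in the tether; 7-endo attack at C6 and attack on the electron-rich furan are polarity-mismatched. C5 is controlled by C4 in a chair-like transition state in which the vinyl sulfone is equatorial and the flatter ester, not the methyl, takes the axial site on C4, so C6 ends cis to C19. C10 is controlled by the size of the ketal carbon, which takes the pseudo-equatorial site anti to C4 and leaves the new methyl pseudo-axial, so C6 ends trans to C9. The chemoselectivity needed is hydrogen-atom transfer to the isolated alkene only; this is secured because the vinyl sulfone is electron-poor and the furan aromatic. High dilution and slow silane addition disfavour reduction of the radical before closure, and the ethylene glycol cosolvent makes any ketal exchange degenerate. The level of diastereoselection is not precedented for this substitution pattern.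

Step 13
Reactants: 22 methyl (1S,2R,3S)-3-{2-[2-(furan-3-yl)ethyl]-1,3-dioxolan-2-yl}-1,3-dimethyl-2-[(phenylsulfonyl)methyl]cyclohexane-1-carboxylate
Product: 24 methyl (1S,2R,3S)-2-formyl-3-{2-[2-(furan-3-yl)ethyl]-1,3-dioxolan-2-yl}-1,3-dimethylcyclohexane-1-carboxylate, via lithiated sulfone 23 (not isolated)
Conditions: LiN(i-Pr)2 (LDA), THF, −78 °C; then Me3SiOOSiMe3, −78 to −20 °C; aq. NH4Cl
Reagents that add atoms: bis(trimethylsilyl) peroxide, C[Si](C)(C)OO[Si](C)(C)C
Why: Oxidative desulfonylation; the α-sulfonyl carbanion 23 is oxygenated at carbon by the peroxide and benzenesulfinate is then expelled, which leaves the aldehyde. The amide base does not add to the neopentyl ester, and the C5–H between two quaternary carbons is kinetically shielded from enolisation at low temperature.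

Step 14
Reactants: 24 methyl (1S,2R,3S)-2-formyl-3-{2-[2-(furan-3-yl)ethyl]-1,3-dioxolan-2-yl}-1,3-dimethylcyclohexane-1-carboxylate; 25 1-hydroxypropan-2-one (hydroxyacetone, excess)
Product: 26 methyl (1S,2R,3S)-2-[(1S,2S)-1,2-dihydroxy-3-oxobutyl]-3-{2-[2-(furan-3-yl)ethyl]-1,3-dioxolan-2-yl}-1,3-dimethylcyclohexane-1-carboxylate
Conditions: L-proline (30 mol%), DMSO, rt
Reagents that add atoms: none
Why: Proline-catalysed direct enamine aldol; the enamine forms at the hydroxylated carbon of hydroxyacetone and adds through a hydrogen-bonded chair-like transition state, giving the anti-diol with (6S,7S) configuration under catalyst control. α-Branched aldehydes that cannot self-condense are the preferred acceptors for this reaction.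

Step 15
Reactants: 26 methyl (1S,2R,3S)-2-[(1S,2S)-1,2-dihydroxy-3-oxobutyl]-3-{2-[2-(furan-3-yl)ethyl]-1,3-dioxolan-2-yl}-1,3-dimethylcyclohexane-1-carboxylate
Product: 27 (3S,3aR,4S,7aS)-4-{2-[2-(furan-3-yl)ethyl]-1,3-dioxolan-2-yl}-3-[(1S)-1-hydroxy-2-oxopropyl]-4,7a-dimethylhexahydro-2-benzofuran-1(3H)-one
Conditions: PPTS (cat.), toluene, 60 °C
Reagents that add atoms: none
Why: Acid-catalysed lactonisation; O6 and the C19 ester are cis on adjacent ring carbons, so the five-membered lactone closes readily, and under reversible acid catalysis it is favoured over the six-membered lactone through O7. Anhydrous mild acid leaves the ketal and the C6 and C7 configurations unchanged.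

Step 16
Reactants: 27 (3S,3aR,4S,7aS)-4-{2-[2-(furan-3-yl)ethyl]-1,3-dioxolan-2-yl}-3-[(1S)-1-hydroxy-2-oxopropyl]-4,7a-dimethylhexahydro-2-benzofuran-1(3H)-one
Product: 28 (3S,3aR,4S,7aS)-3-[(1S)-1-(acetyloxy)-2-oxopropyl]-4-{2-[2-(furan-3-yl)ethyl]-1,3-dioxolan-2-yl}-4,7a-dimethylhexahydro-2-benzofuran-1(3H)-one
Conditions: Ac2O, pyridine, DMAP (cat.), CH2Cl2, 0 °C
Reagents that add atoms: acetic anhydride, CC(=O)OC(C)=O
Why: Nucleophile-catalysed acylation of the only free hydroxyl (O7); low temperature and short reaction time keep the β-acyloxy ketone from eliminating or epimerising at C7.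

Step 17
Reactants: 28 (3S,3aR,4S,7aS)-3-[(1S)-1-(acetyloxy)-2-oxopropyl]-4-{2-[2-(furan-3-yl)ethyl]-1,3-dioxolan-2-yl}-4,7a-dimethylhexahydro-2-benzofuran-1(3H)-one
Product: 29 (3S,3aR,4S,7aS)-3-[(1S)-1-(acetyloxy)-2-oxopropyl]-4-[3-(furan-3-yl)propanoyl]-4,7a-dimethylhexahydro-2-benzofuran-1(3H)-one (CNP0170401.2)
Conditions: 1 M aq. HCl, THF, rt
Reagents that add atoms: water, O
Why: Acid-catalysed ketal hydrolysis; dilute acid at room temperature is tolerated by the 3-alkylfuran, the lactone and the acetate, and it is too weak to equilibrate C7.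

## Compound list

1 | furan-3-carbaldehyde | O=Cc1ccoc1 | starting material
2 | diethyl {2-[methoxy(methyl)amino]-2-oxoethyl}phosphonate | CCOP(=O)(CC(=O)N(C)OC)OCC | starting material
3 | (2E)-3-(furan-3-yl)-N-methoxy-N-methylprop-2-enamide | CON(C)C(=O)/C=C/c1ccoc1 | intermediate
4 | 3-(furan-3-yl)-N-methoxy-N-methylpropanamide | CON(C)C(=O)CCc1ccoc1 | intermediate
5 | 5-chloropent-1-yne | C#CCCCCl | starting material
6 | 9-[(1Z)-2-bromo-5-chloropent-1-en-1-yl]-9-borabicyclo[3.3.1]nonane | Br/C(CCCCl)=C\B1C2CCCC1CCC2 | intermediate
7 | 2-bromo-5-chloropent-1-ene | C=C(Br)CCCCl | intermediate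
8 | (5-chloropent-1-en-2-yl)lithium | [Li]C(=C)CCCCl | intermediate
9 | lithium 7-chloro-1-(furan-3-yl)-3-[methoxy(methyl)amino]-4-methylideneheptan-3-olate (racemic) | [Li]OC(CCc1ccoc1)(N(C)OC)C(=C)CCCCl | intermediate
10 | 7-chloro-1-(furan-3-yl)-4-methylideneheptan-3-one | O=C(CCc1ccoc1)C(=C)CCCCl | intermediate
11 | 2-(5-chloropent-1-en-2-yl)-2-[2-(furan-3-yl)ethyl]-1,3-dioxolane | ClCCCC(=C)C1(CCc2ccoc2)OCCO1 | intermediate
12 | dimethyl 2-methylpropanedioate (dimethyl methylmalonate) | COC(=O)C(C)C(=O)OC | starting material
13 | 2-[2-(furan-3-yl)ethyl]-2-(5-iodopent-1-en-2-yl)-1,3-dioxolane | ICCCC(=C)C1(CCc2ccoc2)OCCO1 | intermediate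
14 | dimethyl 2-(4-{2-[2-(furan-3-yl)ethyl]-1,3-dioxolan-2-yl}pent-4-en-1-yl)-2-methylpropanedioate | COC(=O)C(C)(CCCC(=C)C1(CCc2ccoc2)OCCO1)C(=O)OC | intermediate
15 | (2R)-6-{2-[2-(furan-3-yl)ethyl]-1,3-dioxolan-2-yl}-2-(methoxycarbonyl)-2-methylhept-6-enoic acid | OC(=O)[C@@](C)(CCCC(=C)C1(CCc2ccoc2)OCCO1)C(=O)OC | intermediate
16 | (2S)-6-{2-[2-(furan-3-yl)ethyl]-1,3-dioxolan-2-yl}-2-(hydroxymethyl)-2-methylhept-6-enoic acid | OC(=O)[C@@](C)(CCCC(=C)C1(CCc2ccoc2)OCCO1)CO | intermediate
17 | methyl (2S)-6-{2-[2-(furan-3-yl)ethyl]-1,3-dioxolan-2-yl}-2-(hydroxymethyl)-2-methylhept-6-enoate | COC(=O)[C@@](C)(CCCC(=C)C1(CCc2ccoc2)OCCO1)CO | intermediate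
18 | methyl (2S)-2-formyl-6-{2-[2-(furan-3-yl)ethyl]-1,3-dioxolan-2-yl}-2-methylhept-6-enoate | COC(=O)[C@@](C)(CCCC(=C)C1(CCc2ccoc2)OCCO1)C=O | intermediate
19 | diethyl [(phenylsulfonyl)methyl]phosphonate | CCOP(=O)(CS(=O)(=O)c1ccccc1)OCC | starting material
20 | sodium salt of diethyl [(phenylsulfonyl)methyl]phosphonate (carbanion) | [Na+].CCOP(=O)([CH-]S(=O)(=O)c1ccccc1)OCC | intermediate
21 | methyl (2S)-6-{2-[2-(furan-3-yl)ethyl]-1,3-dioxolan-2-yl}-2-methyl-2-[(E)-2-(phenylsulfonyl)ethenyl]hept-6-enoate | COC(=O)[C@@](C)(CCCC(=C)C1(CCc2ccoc2)OCCO1)/C=C/S(=O)(=O)c1ccccc1 | intermediate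
22 | methyl (1S,2R,3S)-3-{2-[2-(furan-3-yl)ethyl]-1,3-dioxolan-2-yl}-1,3-dimethyl-2-[(phenylsulfonyl)methyl]cyclohexane-1-carboxylate | COC(=O)[C@@]1(C)CCC[C@](C)(C2(CCc3ccoc3)OCCO2)[C@H]1CS(=O)(=O)c1ccccc1 | intermediate
23 | α-lithio derivative of 22 (lithium on the sulfonyl-bearing carbon C6) | COC(=O)[C@@]1(C)CCC[C@](C)(C2(CCc3ccoc3)OCCO2)[C@H]1C([Li])S(=O)(=O)c1ccccc1 | intermediate
24 | methyl (1S,2R,3S)-2-formyl-3-{2-[2-(furan-3-yl)ethyl]-1,3-dioxolan-2-yl}-1,3-dimethylcyclohexane-1-carboxylate | COC(=O)[C@@]1(C)CCC[C@](C)(C2(CCc3ccoc3)OCCO2)[C@H]1C=O | intermediate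
25 | 1-hydroxypropan-2-one (hydroxyacetone) | CC(=O)CO | starting material
26 | methyl (1S,2R,3S)-2-[(1S,2S)-1,2-dihydroxy-3-oxobutyl]-3-{2-[2-(furan-3-yl)ethyl]-1,3-dioxolan-2-yl}-1,3-dimethylcyclohexane-1-carboxylate | CC(=O)[C@@H](O)[C@@H](O)[C@H]1[C@@](C)(C(=O)OC)CCC[C@]1(C)C1(CCc2ccoc2)OCCO1 | intermediate
27 | (3S,3aR,4S,7aS)-4-{2-[2-(furan-3-yl)ethyl]-1,3-dioxolan-2-yl}-3-[(1S)-1-hydroxy-2-oxopropyl]-4,7a-dimethylhexahydro-2-benzofuran-1(3H)-one | CC(=O)[C@@H](O)[C@H]1OC(=O)[C@@]2(C)CCC[C@](C)(C3(CCc4ccoc4)OCCO3)[C@@H]12 | intermediate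
28 | (3S,3aR,4S,7aS)-3-[(1S)-1-(acetyloxy)-2-oxopropyl]-4-{2-[2-(furan-3-yl)ethyl]-1,3-dioxolan-2-yl}-4,7a-dimethylhexahydro-2-benzofuran-1(3H)-one | CC(=O)O[C@H](C(C)=O)[C@H]1OC(=O)[C@@]2(C)CCC[C@](C)(C3(CCc4ccoc4)OCCO3)[C@@H]12 | intermediate
29 | (3S,3aR,4S,7aS)-3-[(1S)-1-(acetyloxy)-2-oxopropyl]-4-[3-(furan-3-yl)propanoyl]-4,7a-dimethylhexahydro-2-benzofuran-1(3H)-one (CNP0170401.2) | CC(=O)O[C@H](C(C)=O)[C@H]1OC(=O)[C@@]2(C)CCC[C@](C)(C(=O)CCc3ccoc3)[C@@H]12 | target

## Step count and least certain steps

Total: 17 steps. Longest linear sequence: 16 steps (steps 1, 2 and 4 to 17 from furan-3-carbaldehyde); step 3 is a one-step branch. C4 is set in step 7, C5 and C10 in step 12, C6 and C7 in step 14; none is enolisable under the later conditions except C7, which sees only mild acid and brief cold base.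

**Step 12 (key step).** The likely failures are poor facial selectivity at C10 or C5 and reduction of the tertiary radical before it closes. The two chair-like arrangements differ only by an axial ester versus an axial methyl on C4, and 6-exo closure onto a β-substituted acceptor next to a quaternary carbon is slow.
Fallback: form the same bond with reversed polarity. Starting from 21, hydrolysis of the ketal (1 M aq. HCl, THF) gives the α-methylene ketone methyl (2S)-9-(furan-3-yl)-2-methyl-6-methylidene-7-oxo-2-[(E)-2-(phenylsulfonyl)ethenyl]nonanoate F1. Conjugate hydride delivery with LiBH(s-Bu)3 at −78 °C gives the C10 enolate regiospecifically, and this enolate closes 6-exo onto the vinyl sulfone (reductive Michael cyclisation). The product is the keto sulfone methyl (1S,2R,3S)-3-[3-(furan-3-yl)propanoyl]-1,3-dimethyl-2-[(phenylsulfonyl)methyl]cyclohexane-1-carboxylate F2. Ketalisation as in step 5 returns to 22.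

**Step 7.** The likely failure is low or reversed discrimination between the two ester groups, because the esterase distinguishes the C4 substituents by size and the chain of 14 is branched and functionalised.
Fallback: classical resolution in place of the enzyme. Starting from 14, one equivalent of KOH in methanol gives the racemic half-ester 6-{2-[2-(furan-3-yl)ethyl]-1,3-dioxolan-2-yl}-2-(methoxycarbonyl)-2-methylhept-6-enoic acid F3. Crystallisation with 1-phenylethylamine (whichever enantiomer gives the less soluble salt of the (R)-acid) gives the 1-phenylethylammonium salt of the (R)-half-ester F4. Mild acidification returns to 15.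

**Step 14.** The likely failures are slow addition to a carbonyl flanked by two quaternary carbons, and erosion of facial selectivity if the C5 centre opposes the catalyst.
Fallback: olefination, epoxidation and inverting lactonisation. Starting from 24, Wittig reaction with 1-(triphenylphosphoranylidene)propan-2-one gives the E-enone methyl (1S,2R,3S)-3-{2-[2-(furan-3-yl)ethyl]-1,3-dioxolan-2-yl}-1,3-dimethyl-2-[(1E)-3-oxobut-1-en-1-yl]cyclohexane-1-carboxylate F5. Nucleophilic epoxidation with H2O2 and a 9-amino-9-deoxy-epi-cinchona amine salt as iminium catalyst gives the trans-epoxy ketone with (6R,7S) configuration, methyl (1S,2R,3S)-2-[(2R,3S)-3-acetyloxiran-2-yl]-3-{2-[2-(furan-3-yl)ethyl]-1,3-dioxolan-2-yl}-1,3-dimethylcyclohexane-1-carboxylate F6. With BF3·OEt2 in CH2Cl2 at low temperature, followed by water, the C19 ester carbonyl opens the epoxide at C6 with inversion (5-exo) and the methyl group is lost. This gives the anti O6/O7 pattern and returns to 27 directly, so step 15 is bypassed.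

**Step 13.** The likely failures are epimerisation at C5 or condensation of the aldehyde while it is released in a basic, silanolate-containing medium, and incomplete oxygen transfer to a very hindered carbanion.
Fallback: release the aldehyde under neutral conditions through a vinyl group. Starting from 22, the carbanion 23 is alkylated with (iodomethyl)trimethylsilane to give methyl (1S,2R,3S)-3-{2-[2-(furan-3-yl)ethyl]-1,3-dioxolan-2-yl}-1,3-dimethyl-2-[1-(phenylsulfonyl)-2-(trimethylsilyl)ethyl]cyclohexane-1-carboxylate F7. Fluoride-induced elimination (Bu4NF, THF) gives the vinyl compound methyl (1S,2R,3S)-2-ethenyl-3-{2-[2-(furan-3-yl)ethyl]-1,3-dioxolan-2-yl}-1,3-dimethylcyclohexane-1-carboxylate F8. Lemieux–Johnson cleavage (OsO4 cat., NaIO4, 2,6-lutidine, dioxane/water) passes through the diol methyl (1S,2R,3S)-2-(1,2-dihydroxyethyl)-3-{2-[2-(furan-3-yl)ethyl]-1,3-dioxolan-2-yl}-1,3-dimethylcyclohexane-1-carboxylate F9 and returns to 24.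

**Step 5.** The likely failures are conjugate addition of the glycol unit to the α-methylene ketone and acid-induced alkylation of the furan by the intermediate oxocarbenium ion.
Fallback: mask the alkene during ketalisation. Starting from 10, thiophenol with catalytic Et3N gives the β-phenylthio ketone 7-chloro-1-(furan-3-yl)-4-[(phenylsulfanyl)methyl]heptan-3-one F10. Ordinary ketalisation (ethylene glycol, PPTS, benzene, water removal) gives 2-{5-chloro-1-(phenylsulfanyl)pentan-2-yl}-2-[2-(furan-3-yl)ethyl]-1,3-dioxolane F11. NaIO4 in aqueous methanol gives the sulfoxide 2-{5-chloro-1-(phenylsulfinyl)pentan-2-yl}-2-[2-(furan-3-yl)ethyl]-1,3-dioxolane F12. Thermal syn-elimination (toluene, 110 °C, CaCO3) can only form the C10=CH2 alkene and returns to 11.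

## Further compounds

F1 | step 12 | methyl (2S)-9-(furan-3-yl)-2-methyl-6-methylidene-7-oxo-2-[(E)-2-(phenylsulfonyl)ethenyl]nonanoate | COC(=O)[C@@](C)(CCCC(=C)C(=O)CCc1ccoc1)/C=C/S(=O)(=O)c1ccccc1
F2 | step 12 | methyl (1S,2R,3S)-3-[3-(furan-3-yl)propanoyl]-1,3-dimethyl-2-[(phenylsulfonyl)methyl]cyclohexane-1-carboxylate | COC(=O)[C@@]1(C)CCC[C@](C)(C(=O)CCc2ccoc2)[C@H]1CS(=O)(=O)c1ccccc1
F3 | step 7 | racemic 6-{2-[2-(furan-3-yl)ethyl]-1,3-dioxolan-2-yl}-2-(methoxycarbonyl)-2-methylhept-6-enoic acid | OC(=O)C(C)(CCCC(=C)C1(CCc2ccoc2)OCCO1)C(=O)OC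
F4 | step 7 | 1-phenylethylammonium (2R)-6-{2-[2-(furan-3-yl)ethyl]-1,3-dioxolan-2-yl}-2-(methoxycarbonyl)-2-methylhept-6-enoate (amine stereochemistry not shown) | CC([NH3+])c1ccccc1.[O-]C(=O)[C@@](C)(CCCC(=C)C1(CCc2ccoc2)OCCO1)C(=O)OC
F5 | step 14 | methyl (1S,2R,3S)-3-{2-[2-(furan-3-yl)ethyl]-1,3-dioxolan-2-yl}-1,3-dimethyl-2-[(1E)-3-oxobut-1-en-1-yl]cyclohexane-1-carboxylate | COC(=O)[C@@]1(C)CCC[C@](C)(C2(CCc3ccoc3)OCCO2)[C@H]1/C=C/C(C)=O
F6 | step 14 | methyl (1S,2R,3S)-2-[(2R,3S)-3-acetyloxiran-2-yl]-3-{2-[2-(furan-3-yl)ethyl]-1,3-dioxolan-2-yl}-1,3-dimethylcyclohexane-1-carboxylate | COC(=O)[C@@]1(C)CCC[C@](C)(C2(CCc3ccoc3)OCCO2)[C@H]1[C@H]1O[C@@H]1C(C)=O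
F7 | step 13 | methyl (1S,2R,3S)-3-{2-[2-(furan-3-yl)ethyl]-1,3-dioxolan-2-yl}-1,3-dimethyl-2-[1-(phenylsulfonyl)-2-(trimethylsilyl)ethyl]cyclohexane-1-carboxylate | COC(=O)[C@@]1(C)CCC[C@](C)(C2(CCc3ccoc3)OCCO2)[C@H]1C(C[Si](C)(C)C)S(=O)(=O)c1ccccc1
F8 | step 13 | methyl (1S,2R,3S)-2-ethenyl-3-{2-[2-(furan-3-yl)ethyl]-1,3-dioxolan-2-yl}-1,3-dimethylcyclohexane-1-carboxylate | COC(=O)[C@@]1(C)CCC[C@](C)(C2(CCc3ccoc3)OCCO2)[C@H]1C=C
F9 | step 13 | methyl (1S,2R,3S)-2-(1,2-dihydroxyethyl)-3-{2-[2-(furan-3-yl)ethyl]-1,3-dioxolan-2-yl}-1,3-dimethylcyclohexane-1-carboxylate | COC(=O)[C@@]1(C)CCC[C@](C)(C2(CCc3ccoc3)OCCO2)[C@H]1C(O)CO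
F10 | step 5 | 7-chloro-1-(furan-3-yl)-4-[(phenylsulfanyl)methyl]heptan-3-one | O=C(CCc1ccoc1)C(CSc1ccccc1)CCCCl
F11 | step 5 | 2-{5-chloro-1-(phenylsulfanyl)pentan-2-yl}-2-[2-(furan-3-yl)ethyl]-1,3-dioxolane | ClCCCC(CSc1ccccc1)C1(CCc2ccoc2)OCCO1
F12 | step 5 | 2-{5-chloro-1-(phenylsulfinyl)pentan-2-yl}-2-[2-(furan-3-yl)ethyl]-1,3-dioxolane | ClCCCC(CS(=O)c1ccccc1)C1(CCc2ccoc2)OCCO1
A1 | alternative 1 | 3-methyl-2H-pyran-2-one | CC1=CC=COC1=O
A2 | alternative 1 | (5R)-3-methyl-5-{[(1R,2S,5R)-5-methyl-2-(propan-2-yl)cyclohexyl]oxy}furan-2(5H)-one | CC(C)[C@@H]2CC[C@@H](C)C[C@H]2O[C@@H]1OC(=O)C(C)=C1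
A3 | alternative 1 | endo bridged bis-lactone Diels–Alder adduct | CC(C)[C@@H]4CC[C@@H](C)C[C@H]4O[C@@H]1OC(=O)[C@@]2(C)[C@H]3C=C[C@](C)(C(=O)O3)[C@@H]12
A4 | alternative 2 | triene with (1E)-dienyl acetate, tether on the inner diene position and E-enone | CC(=O)O/C=C(C)/C=C(/C)CCC[C@](C)(CO[Si](c1ccccc1)(c1ccccc1)C(C)(C)C)/C=C/C(C)=O
A5 | alternative 2 | cis-fused octalin with C6 acetyl and C7 acetate | CC(=O)O[C@@H]1C(C)=C[C@@]2(C)CCC[C@](C)(CO[Si](c3ccccc3)(c3ccccc3)C(C)(C)C)[C@H]2[C@@H]1C(C)=O
A6 | alternative 3 | ten-membered allylic lactone with E ring alkene | O=C1CCCC[C@](C)(CO[Si](C)(C)C(C)(C)C)/C=C/[C@H](O1)[C@H](C)O[Si](C)(C)C(C)(C)C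
A7 | alternative 3 | cis-2-alkenylcyclohexanecarboxylic acid | OC(=O)[C@H]1CCC[C@](C)(CO[Si](C)(C)C(C)(C)C)[C@H]1/C=C/[C@H](C)O[Si](C)(C)C(C)(C)C
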